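**Assumption:** the target has no stereocentre, stereogenic axis or stereogenic double bond, so it is achiral and the requirement "single enantiomer" is met by the compound itself.

**Strategy in one sentence:** the C7–S bond is made last, by anodic oxidation of the unprotected methylcatechol 4 in the presence of sodium methanesulfinate 5, through an o-quinone → p-quinone methide relay that copies the way the benzylic position of the algal bromophenols is presumed to be functionalised. The key step is therefore both electrochemical and biomimetic.

**Compound numbers (fixed for the whole text):** 1 creosol; 2 dibromocreosol; 3 cyclic bromoborane (in flask); 4 dibromo-methylcatechol; 5 sodium methanesulfinate; 6 o-quinone (in flask); 7 p-quinone methide (in flask); 8 target.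

## Analysis of the target

Target 8 is 3,4-dibromo-5-[(methylsulfonyl)methyl]benzene-1,2-diol: a single benzene ring with five of its six positions substituted and no other ring. Atom numbering used throughout: C1 carries the benzylic carbon C7 (C7H2–SO2–C8H3), C2 and C3 carry Br, C4 and C5 carry the hydroxyls O4–H and O5–H, C6 carries H. There is no stereogenic element, so the problems are regiochemical and chemoselective.

The sensitive groups are:
- the catechol O4/O5, which is easily oxidised to an o-quinone;
- the two aryl bromides, which rule out organometallic, strongly reducing and most Pd-based steps;
- the p-hydroxybenzyl sulfone unit, which can expel sulfinate from the C4 phenolate under base.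

Two things make the synthesis hard. The bromines must sit on C2 and C3 while C6, which is also ortho to a hydroxyl, keeps its hydrogen. And C7–S normally requires a protected catechol plus a benzylic leaving group, which costs steps at both ends.

The feature the route exploits is that O4–C4 lies para to C1–C7 across the ring, with O5–C5 next to it. The unit C7–C1···C4(O4)–C5(O5) is a 4-alkylcatechol, the two-electron-reduced form of the o-quinone C4=O/C5=O, whose tautomer is the p-quinone methide C7=C1···C4=O. In that quinone the ring β-carbons C1 and C2 are fully substituted and C3 carries Br. C7 is therefore the only position where a nucleophile can add and restore the benzene ring without loss of a substituent. The catechol can thus serve as the activating group for C7–H.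

## Retrosynthetic reasoning

**First disconnection, C7–S (8 ⇒ 4 + 5).** C7–S is the only bond joining the two building blocks of 8, and the S–C8 bond is available ready-made in sulfinate 5. The cut is made at the hydrocarbon oxidation level, C7–H of methylcatechol 4, not at that of a benzylic halide. In the forward direction, anodic two-electron oxidation of 4 gives o-quinone 6, a proton shift from C7 to O5 turns 6 into p-quinone methide 7, and 1,6-addition of 5 at C7 restores the ring and both free hydroxyls. The gain is that no phenol protection, no benzylic leaving group and no redox adjustment at C7 are needed, and 8 is the last compound formed. The forward step must oxidise 4 in the presence of 5 without oxidising 5 or 8, and must deliver sulfur to C7 and not to C2 or C3.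

**Second disconnection, O5–CH3 (4 ⇒ 2).** Catechol 4 is traced to its O5-methyl ether 2. The methyl group is kept for one step only because it makes O4 and O5 different in the preceding bromination. In the forward direction a boron Lewis acid cleaves the ether through the cyclic boron ester 3, which the aqueous quench hydrolyses to 4.

**Third disconnection, C2–Br and C3–Br together (2 ⇒ 1).** Both C–Br bonds are cut in one operation because in 1 each position is controlled by one oxygen alone. C3 is ortho to the free hydroxyl O4, whose para position C1 is blocked by C7. C2 is para to the methoxy group on O5. C6 is meta to O4 and lies between the methoxy-bearing C5 and C1, so it is the least reactive open position and keeps its hydrogen. A free catechol at this stage would offer two equally strong directors and no such differentiation. Compounds 1 and 5 are commercial bulk chemicals, and 1 already contains C1–C7 and both oxygens.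

## Alternatives that were turned down

**Alternative 1:** the textbook route, C7–S by substitution at a benzylic electrophile.
- Disconnection: C7–S as sulfinate plus benzylic alcohol or halide, with C7 entering as an aldehyde carbon.
- Forward: vanillin A1 is brominated twice to 2,3-dibromo-4-hydroxy-5-methoxybenzaldehyde A2, demethylated and reduced to 2,3-dibromo-4,5-dihydroxybenzyl alcohol A3, which is activated and displaced with 5 to give 8.
- Why turned down: C7 is bought at the aldehyde level and must be reduced and then activated, so the route is five to six steps against three. It uses the same ortho-to-OH / para-to-OMe bromination logic, so nothing is gained for the arene. A3 and its halides ionise readily to the C7 quinone methide and self-condense to ethers and oligomers, so the least stable intermediate is handled in the most demanding step.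

**Alternative 2:** three-component sulfone assembly.
- Disconnection: C7–S and S–C8 at once, sulfur entering as an SO2 surrogate.
- Forward: 2,3-dibromo-1-(bromomethyl)-4,5-dimethoxybenzene A4 (from 2 by O-methylation and radical bromination) is reductively sulfinated to sodium (2,3-dibromo-4,5-dimethoxyphenyl)methanesulfinate A5, which is S-methylated in the same flask to the dimethyl ether A6 of the target; twofold ether cleavage gives 8.
- Why turned down: the S–C8 bond is already present in commercial 5, so building it creates no complexity. The reductive or organometallic conditions of sulfination act on a substrate with two aryl C–Br bonds, one of them ortho to the reacting benzylic centre. A5 is ambident and can also lose SO2. Protection, bromination and two final deprotections bring the count to six or seven steps.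

**Alternative 3:** bromination last, the biosynthetic order.
- Disconnection: C2–Br and C3–Br on the finished sulfonyl catechol.
- Forward: twofold electrophilic or haloperoxidase-type bromination of 4-[(methylsulfonyl)methyl]benzene-1,2-diol A7.
- Why turned down: in A7 both oxygens are free hydroxyls. After the first bromine enters at C2 (para to O5), C3 (ortho to O4) and C6 (ortho to O5) are activated almost equally, and the weakly withdrawing C7 substituent does not decide between them. Formation of the isomer A8 (Br on C2 and C6), which differs from 8 only in the placement of one bromine and would be hard to separate, cannot be excluded by any structural argument. A7 itself needs three to four steps, and the free catechol is exposed to an oxidising halogen source at the end.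

Key step: step 3

## Route

Step 1
Reactants: 1 2-methoxy-4-methylphenol (creosol)
Product: 2 2,3-dibromo-6-methoxy-4-methylphenol
Conditions: Br2 (2.05 equiv), AcOH, 10 °C → rt, dark
Reagents that add atoms: bromine, BrBr
Why: Twofold electrophilic aromatic bromination: the free hydroxyl O4 directs one bromine ortho to itself (C3, the para position C1 being blocked) and the methoxy group on O5 directs the other para to itself (C2); C6 is meta to the hydroxyl and wedged between C5–OMe and C1–CH3, so it should stay C–H when the bromine charge is limited to two equivalents, the pattern established for 4-substituted guaiacols.

Step 2
Reactants: 2 2,3-dibromo-6-methoxy-4-methylphenol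
Product: 4 3,4-dibromo-5-methylbenzene-1,2-diol, via cyclic bromoborane 3 (not isolated)
Conditions: BBr3 (2.5 equiv), CH2Cl2, −78 °C → rt; then H2O, 0 °C
Reagents that add atoms: none
Why: Lewis-acid cleavage of an aryl methyl ether (BBr3 demethylation): boration of O4, coordination of O5 and SN2 attack of bromide on the O-methyl carbon give the cyclic bromoborane 3, which the aqueous quench hydrolyses to catechol 4; aryl bromides and the C7 methyl group are inert to the reagent, and the electron-poor catechol should tolerate the acidic work-up.

Step 3
Reactants: 4 3,4-dibromo-5-methylbenzene-1,2-diol; 5 sodium methanesulfinate
Product: 8 3,4-dibromo-5-[(methylsulfonyl)methyl]benzene-1,2-diol (CNP0131477.0), via ortho-quinone 6 (not isolated), via para-quinone methide 7 (not isolated)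
Conditions: graphite felt (+) / Pt (−), undivided cell, constant potential at the first anodic wave of 4 (ca. +0.45 V vs Ag/AgCl), 2.1 F/mol; 5 (3 equiv), NaOAc/AcOH buffer (0.2 M, pH ca. 5.5), MeCN/H2O 1:1, Ar, 20 °C
Reagents that add atoms: none
Why: Proposed new method: anodic benzylic C–H sulfonylation of a 4-methylcatechol through an o-quinone to p-quinone methide relay; the closest known reaction types are the anodic oxidation of catechols in the presence of sulfinates (Michael trapping of the o-quinone), the isomerisation of 4-alkyl-o-quinones to 2-hydroxy-p-quinone methides, and the 1,6-addition of sulfinates to p-quinone methides. Mechanism: 4 loses two electrons and two protons at the carbon anode to give o-quinone 6; the C7 protons of 6 are vinylogous α-protons of C5=O, further acidified by the bromines on C2 and C3, and acetate-mediated proton transfer from C7 to O5 gives p-quinone methide 7; the sulfur of 5 adds to C7 (1,6-addition) and protonation of the C4 phenolate gives 8. No ring is closed and no stereocentre is formed. The step needs site selectivity for C7 over the ring: in 6 both enone β-carbons (C1, C2) are fully substituted and C3 bears Br, so ring addition cannot end in an aromatic product without C–Br cleavage and should be reversible, whereas attack at C7 of 7 is the only addition that restores the benzene ring. It needs chemoselectivity at the anode: the catechol wave of 4 should lie well below the oxidation of 5, so the potential is held there, and 8 (CH2SO2CH3 in place of CH3) should be harder to oxidise than 4, which protects the product. Kinetic O-attack of the ambident sulfinate would give a labile benzylic sulfinate ester that re-ionises to 7 and funnels to the sulfone, and cathodic reduction of 6 or 7 in the undivided cell only returns 4.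

## Compound list

1 | 2-methoxy-4-methylphenol (creosol) | COc1cc(C)ccc1O | starting material
2 | 2,3-dibromo-6-methoxy-4-methylphenol | COc1cc(C)c(Br)c(Br)c1O | intermediate
3 | 2,4,5-tribromo-6-methyl-1,3,2-benzodioxaborole (cyclic bromoborane, not isolated) | Cc1cc2OB(Br)Oc2c(Br)c1Br | intermediate
4 | 3,4-dibromo-5-methylbenzene-1,2-diol | Cc1cc(O)c(O)c(Br)c1Br | intermediate
5 | sodium methanesulfinate | CS(=O)[O-].[Na+] | starting material
6 | 3,4-dibromo-5-methylcyclohexa-3,5-diene-1,2-dione (ortho-quinone, not isolated) | CC1=CC(=O)C(=O)C(Br)=C1Br | intermediate
7 | 2,3-dibromo-6-hydroxy-4-methylidenecyclohexa-2,5-dien-1-one (para-quinone methide, not isolated) | C=C1C=C(O)C(=O)C(Br)=C1Br | intermediate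
8 | 3,4-dibromo-5-[(methylsulfonyl)methyl]benzene-1,2-diol (CNP0131477.0) | CS(=O)(=O)Cc1cc(O)c(O)c(Br)c1Br | target

## Step count and risk

Total step count: 3. Longest linear sequence: 3 steps (1 → 2 → 4 → 8); 5 is used as purchased.

**Step 3 (key step, Proposed new method).**
- What may go wrong: the proton shift 6 → 7 may be too slow in the buffered medium, because a primary quinone methide has no stabilising substituent on C7. The o-quinone would then be consumed by addition–elimination of sulfinate at the bromine-bearing C2 (loss of bromide instead of rearomatisation), by hydration, or by self-condensation. Secondary risks are hydration of the quinone methide at C7 in competition with sulfinate, and further oxidation of the product once 4 runs low.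
- Fallback (known chemistry only, sets out from 4, returns at 8): acetylation (Ac2O, pyridine) gives 3,4-dibromo-5-methyl-1,2-phenylene diacetate F1. Wohl–Ziegler bromination (NBS, AIBN, PhCF3, reflux) of this electron-poor arene gives 3,4-dibromo-5-(bromomethyl)-1,2-phenylene diacetate F2. SN2 displacement with 5 in DMF gives 3,4-dibromo-5-[(methylsulfonyl)methyl]-1,2-phenylene diacetate F3. Acid methanolysis (HCl, MeOH) removes both acetates and gives 8; acid is chosen because base would expel sulfinate from the C4 phenolate.

**Step 1.**
- What may go wrong: incomplete site control in the second bromination (attack at C6, or ipso attack at C1 followed by bromine migration), and oxidation of the very electron-rich phenol by excess halogen, leading to bromination at C7 through a quinone methide.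
- Fallback (sets out from 1, returns at 2): each bromine is introduced under one director at a time. Acetylation of 1 (Ac2O, pyridine) gives 2-methoxy-4-methylphenyl acetate F4, in which O4 is a weak director. Bromination (Br2, AcOH) then goes para to the methoxy group to give 5-bromo-2-methoxy-4-methylphenyl acetate F5. Methanolysis (K2CO3, MeOH) gives 5-bromo-2-methoxy-4-methylphenol F6. One equivalent of bromine places the second halogen ortho to the liberated hydroxyl and gives 2.

**Step 2.**
- What may go wrong: acid-promoted migration or loss of a ring bromine in the HBr-rich medium, incomplete ether cleavage, and air oxidation of the catechol during work-up.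
- Fallback (sets out from 2, returns at 4): oxidative instead of acidic demethylation. IBX in DMF oxidises the guaiacol unit of 2 to o-quinone 6 with loss of the O5-methyl group as methanol, and reduction in the same flask with aqueous sodium dithionite gives 4. This fallback makes no compound outside the compound list (F0).

## Further compounds

F1 | step 3 | 3,4-dibromo-5-methyl-1,2-phenylene diacetate | CC(=O)Oc1cc(C)c(Br)c(Br)c1OC(C)=O
F2 | step 3 | 3,4-dibromo-5-(bromomethyl)-1,2-phenylene diacetate | CC(=O)Oc1cc(CBr)c(Br)c(Br)c1OC(C)=O
F3 | step 3 | 3,4-dibromo-5-[(methylsulfonyl)methyl]-1,2-phenylene diacetate | CC(=O)Oc1cc(CS(C)(=O)=O)c(Br)c(Br)c1OC(C)=O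
F4 | step 1 | 2-methoxy-4-methylphenyl acetate | COc1cc(C)ccc1OC(C)=O
F5 | step 1 | 5-bromo-2-methoxy-4-methylphenyl acetate | COc1cc(C)c(Br)cc1OC(C)=O
F6 | step 1 | 5-bromo-2-methoxy-4-methylphenol | COc1cc(C)c(Br)cc1O
F0 | step 2 | none | none
A1 | alternative 1 | 4-hydroxy-3-methoxybenzaldehyde (vanillin) | COc1cc(C=O)ccc1O
A2 | alternative 1 | 2,3-dibromo-4-hydroxy-5-methoxybenzaldehyde | COc1cc(C=O)c(Br)c(Br)c1O
A3 | alternative 1 | 2,3-dibromo-4,5-dihydroxybenzyl alcohol | OCc1cc(O)c(O)c(Br)c1Br
A4 | alternative 2 | 2,3-dibromo-1-(bromomethyl)-4,5-dimethoxybenzene | COc1cc(CBr)c(Br)c(Br)c1OC
A5 | alternative 2 | sodium (2,3-dibromo-4,5-dimethoxyphenyl)methanesulfinate | COc1cc(CS(=O)[O-])c(Br)c(Br)c1OC.[Na+]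
A6 | alternative 2 | 2,3-dibromo-4,5-dimethoxy-1-[(methylsulfonyl)methyl]benzene | COc1cc(CS(C)(=O)=O)c(Br)c(Br)c1OC
A7 | alternative 3 | 4-[(methylsulfonyl)methyl]benzene-1,2-diol | CS(=O)(=O)Cc1ccc(O)c(O)c1
A8 | alternative 3 | 3,5-dibromo-4-[(methylsulfonyl)methyl]benzene-1,2-diol | CS(=O)(=O)Cc1c(Br)cc(O)c(O)c1Br
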